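**Strategy.** The plan rests on cutting the bond between the aromatic carbon of the vanilloyl ring and the ester carbonyl carbon. The carbonyl carbon is carried by the terpenoid half as a six-membered cyclic carbonate that ties the tertiary C3 hydroxyl on the cyclopentane ring to the secondary C4 oxygen on the cycloheptene ring (azulene numbering). A 4-silyloxy-3-methoxyphenyllithium opens this tricyclic carbonate: in one operation the aryl–carbonyl bond forms, the acyl group stays on O-C4 and the C3 hydroxyl is released. The hydroazulene triol is built from (S)-3-methyl-3-vinylcyclopentanone by aldol-lactonization, Mukaiyama aldol, ring-closing metathesis and a hydroxyl-directed reduction.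

Key step: step 14

Remark 1: locants in the text are azulene locants of the target: C3 (C–OH, i-Pr), C3a (ring-fusion CH), C4 (CH–O), C6 (C–OH, Me), C7=C8, C8a (C–Me).
Remark 2: in steps 1 and 4 the catalyst enantiomer is the one that gives the configuration drawn; the sense of induction is assumed from close analogues, and the mirror-image catalyst would be used otherwise.

Step 1
Reactants: 1 3-methylcyclopent-2-en-1-one; 2 ethynyltrimethylsilane
Product: 4 (S)-3-methyl-3-[1-(trimethylsilyl)ethenyl]cyclopentan-1-one, via vinylalane 3 (not isolated)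
Conditions: 2, DIBAL-H, hexanes/THF, 55 °C; then 1, CuCl2·2H2O (5 mol%), chiral sulfonate-bearing NHC–Ag complex (2.5 mol%), THF, 22 °C; aq. Rochelle salt
Reagents that add atoms: none
Why: Hydroalumination of the silylalkyne gives the α-silyl vinylalane, which adds to the β-methyl enone in an NHC–Cu-catalysed enantioselective conjugate addition, the chiral Cu–NHC complex choosing the enone face and so setting the all-carbon quaternary centre as S.

Step 2
Reactants: 4 (S)-3-methyl-3-[1-(trimethylsilyl)ethenyl]cyclopentan-1-one
Product: 5 (S)-3-ethenyl-3-methylcyclopentan-1-one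
Conditions: CF3CO2H, CHCl3, 22 °C
Reagents that add atoms: none
Why: Acid-mediated protodesilylation of the vinylsilane (ipso protonation, then loss of the silyl group) leaves the quaternary centre untouched.

Step 3
Reactants: 5 (S)-3-ethenyl-3-methylcyclopentan-1-one
Product: 7 (S)-3-ethenyl-3,7-dimethyl-6-oxooctanoic acid, via diketone 6 (not isolated)
Conditions: LDA, THF, −78 °C; i-PrCOCl, −78 → 0 °C; then KOH, MeOH/H2O, 60 °C; aq. HCl
Reagents that add atoms: isobutyryl chloride CC(C)C(=O)Cl; potassium hydroxide [K+].[OH-]
Why: Kinetic deprotonation at the CH2 remote from the quaternary carbon and C-acylation give the 2-acylcyclopentanone, which hydroxide opens at the ring carbonyl in a retro-Claisen cleavage to the 6-oxo acid, no stereocentre being formed or put at risk.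

Step 4
Reactants: 7 (S)-3-ethenyl-3,7-dimethyl-6-oxooctanoic acid
Product: 8 (1R,2R,5R)-2-ethenyl-2-methyl-5-(propan-2-yl)-6-oxabicyclo[3.2.0]heptan-7-one
Conditions: TsCl, (R)-HBTM (20 mol%), i-Pr2NEt, LiCl, CH2Cl2, 23 °C
Reagents that add atoms: none
Why: Nucleophile-catalysed aldol-lactonization, in which the ammonium enolate of the activated acid adds to the isopropyl ketone and the aldolate closes the β-lactone, forces the ring oxygen and the lactone carbonyl carbon cis, while the chiral isothiourea rather than the weakly biased Me/vinyl centre should place both on the ring face of the methyl group.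

Step 5
Reactants: 8 β-lactone
Product: 9 (1R,2S,3R)-3-ethenyl-2-(hydroxymethyl)-3-methyl-1-(propan-2-yl)cyclopentan-1-ol
Conditions: LiAlH4, THF, 0 °C; Fieser work-up
Reagents that add atoms: none
Why: Hydride reduction of the strained lactone gives the 1,3-diol without touching a stereocentre.

Step 6
Reactants: 9 diol
Product: 10 (1R,2R,5R)-2-ethenyl-5-hydroxy-2-methyl-5-(propan-2-yl)cyclopentane-1-carbaldehyde
Conditions: Dess–Martin periodinane, NaHCO3, CH2Cl2, 0 → 23 °C
Reagents that add atoms: none
Why: Dess–Martin oxidation affects only the primary alcohol, and the buffered non-basic medium should avoid retro-aldol cleavage or epimerization at the hindered α-carbon.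

Step 7
Reactants: 10 hydroxy aldehyde; 11 2-(trimethylsilyloxy)buta-1,3-diene
Product: 12 5-hydroxy-5-[(1S,2R,5R)-2-ethenyl-5-hydroxy-2-methyl-5-(propan-2-yl)cyclopentyl]pent-1-en-3-one (both C5 carbinol epimers)
Conditions: MgBr2·OEt2, CH2Cl2, −78 → −20 °C; aq. citric acid
Reagents that add atoms: none
Why: Mukaiyama aldol addition of the silyl dienol ether through its terminal CH2 to the Lewis-acid-activated aldehyde installs the β-hydroxy vinyl ketone, and the configuration of the new carbinol is immaterial because this centre is re-set in steps 10 and 11.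

Step 8
Reactants: 12 hydroxy vinyl ketone
Product: 13 (3R,3aS,8aR)-3,4-dihydroxy-8a-methyl-3-(propan-2-yl)-2,3,3a,4,5,8a-hexahydroazulen-6(1H)-one (C4 epimers)
Conditions: Hoveyda–Grubbs II (10 mol%), toluene (2 mM), 80 °C
Reagents that add atoms: none
Why: Ring-closing metathesis between the vinyl ketone and the vinyl group on the quaternary carbon closes the cycloheptenone with loss of ethene, the trans ring fusion following from the trans arrangement of the two arms on the cyclopentane.

Step 9
Reactants: 13 enone diol
Product: 14 (3R,3aS,6S,8aR)-6,8a-dimethyl-3-(propan-2-yl)-1,2,3,3a,4,5,6,8a-octahydroazulene-3,4,6-triol (C4 epimers)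
Conditions: MeLi (4 eq), THF, −78 °C; H2O
Reagents that add atoms: methyllithium [Li]C
Why: 1,2-Addition of methyllithium to the enone (after deprotonation of the two hydroxyls) should occur on the carbonyl face opposite the pseudo-axial angular methyl at C8a, which sits across the C7=C8 bond, so that the new C6 hydroxyl is cis to that methyl (6S).

Step 10
Reactants: 14 triol (C4 epimers)
Product: 15 (3R,3aR,6S,8aR)-3,6-dihydroxy-6,8a-dimethyl-3-(propan-2-yl)-2,3,3a,5,6,8a-hexahydroazulen-4(1H)-one
Conditions: Dess–Martin periodinane, NaHCO3, CH2Cl2, 0 °C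
Reagents that add atoms: none
Why: Dess–Martin oxidation of the only secondary alcohol merges both C4 epimers into one ketone under neutral conditions that spare the two tertiary alcohols.

Step 11
Reactants: 15 dihydroxy ketone
Product: 16 (3R,3aS,4S,6S,8aR)-6,8a-dimethyl-3-(propan-2-yl)-1,2,3,3a,4,5,6,8a-octahydroazulene-3,4,6-triol
Conditions: Me4NBH(OAc)3, MeCN/AcOH, −30 °C
Reagents that add atoms: none
Why: In this Evans–Saksena reduction the acetoxyborohydride binds to either flanking tertiary hydroxyl (C3–OH or C6–OH, both on the face of the angular methyl) and delivers hydride intramolecularly to that face of the C4 ketone, giving the 4S alcohol anti to both hydroxyls.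

Step 12
Reactants: 16 triol
Product: 18 (3R,3aS,4S,6S,8aR)-6-hydroxy-6,8a-dimethyl-3-(propan-2-yl)-1,2,3,3a,4,5,6,8a-octahydroazulene-3,4-diyl carbonate (cyclic), via imidazolide 17 (not isolated)
Conditions: CDI, toluene, 60 °C; then DBU (0.2 eq), 80 °C
Reagents that add atoms: 1,1'-carbonyldiimidazole O=C(n1ccnc1)n1ccnc1
Why: Carbonyldiimidazole acylates only the secondary C4 hydroxyl, and the 1,3-related tertiary C3 hydroxyl then displaces imidazole to close the six-membered cyclic carbonate, a ring the C6 hydroxyl cannot form because it is trans-1,3 to O-C4 across the seven-membered ring.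

Step 13
Reactants: 19 4-bromo-2-methoxyphenol
Product: 20 (4-bromo-2-methoxyphenoxy)(tert-butyl)dimethylsilane
Conditions: TBSCl, imidazole, DMF, 23 °C
Reagents that add atoms: tert-butyldimethylsilyl chloride CC(C)(C)[Si](C)(C)Cl
Why: Standard silylation masks the acidic phenol for the bromine–lithium exchange and gives an ether that fluoride removes at the end.

Step 14
Reactants: 18 cyclic carbonate; 20 aryl bromide silyl ether
Product: 23 (3R,3aS,4S,6S,8aR)-3,6-dihydroxy-6,8a-dimethyl-3-(propan-2-yl)-1,2,3,3a,4,5,6,8a-octahydroazulen-4-yl 4-hydroxy-3-methoxybenzoate, via aryllithium 21 (not isolated), via silyl ether 22 (not isolated)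
Conditions: 20, n-BuLi, THF, −78 °C; separately 18, LiHMDS (1.05 eq), THF, −78 °C; add 21 (2 eq), −78 °C; AcOH; then TBAF, THF, 0 °C
Reagents that add atoms: none
Why: Aryllithium 21 adds to the carbonate carbonyl of 18 to give a lithium hemi-orthoester that collapses by C–O cleavage, so the aryl–carbonyl bond is formed and the carbonate carbon becomes the ester carbon. The closest known reaction type is the opening of cyclic carbonates of tertiary/secondary diols by aryllithiums to hydroxy benzoates. No ring is closed (the 1,3-dioxan-2-one is opened) and no stereocentre is formed; C3, C3a, C4, C6 and C8a are spectators. The step needs mono-addition and the acyl group on O-C4: at −78 °C the strained, twist-boat carbonate is far more electrophilic than the electron-rich aryl ester that results, and the hindered tertiary C3 alkoxide is the group released, any C3 ester being funnelled to the less hindered C4 ester by 1,3-acyl shift through the same tetrahedral intermediate. The C6 hydroxyl, lithiated beforehand with LiHMDS so that it consumes no aryllithium, is trans-1,3 to O-C4 on the seven-membered ring and cannot accept the acyl group. Buffered fluoride then cleaves the phenolic silyl ether in the same flask without touching the ester.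

**Compound list**

1 | 3-methylcyclopent-2-en-1-one | CC1=CC(=O)CC1 | starting material
2 | ethynyltrimethylsilane | C#C[Si](C)(C)C | starting material
3 | [1-(trimethylsilyl)ethenyl]bis(2-methylpropyl)alumane | C=C([Si](C)(C)C)[Al](CC(C)C)CC(C)C | intermediate
4 | (S)-3-methyl-3-[1-(trimethylsilyl)ethenyl]cyclopentan-1-one | C[C@]1(C(=C)[Si](C)(C)C)CCC(=O)C1 | intermediate
5 | (S)-3-ethenyl-3-methylcyclopentan-1-one | C[C@]1(C=C)CCC(=O)C1 | intermediate
6 | (4S)-4-ethenyl-4-methyl-2-(2-methylpropanoyl)cyclopentan-1-one (C2 epimers/enol) | C[C@]1(C=C)CC(C(=O)C(C)C)C(=O)C1 | intermediate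
7 | (S)-3-ethenyl-3,7-dimethyl-6-oxooctanoic acid | OC(=O)C[C@@](C)(C=C)CCC(=O)C(C)C | intermediate
8 | (1R,2R,5R)-2-ethenyl-2-methyl-5-(propan-2-yl)-6-oxabicyclo[3.2.0]heptan-7-one | O=C1O[C@@]2(C(C)C)CC[C@](C)(C=C)[C@@H]12 | intermediate
9 | (1R,2S,3R)-3-ethenyl-2-(hydroxymethyl)-3-methyl-1-(propan-2-yl)cyclopentan-1-ol | OC[C@H]1[C@](O)(C(C)C)CC[C@]1(C)C=C | intermediate
10 | (1R,2R,5R)-2-ethenyl-5-hydroxy-2-methyl-5-(propan-2-yl)cyclopentane-1-carbaldehyde | O=C[C@H]1[C@](O)(C(C)C)CC[C@]1(C)C=C | intermediate
11 | 2-(trimethylsilyloxy)buta-1,3-diene | C=CC(=C)O[Si](C)(C)C | starting material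
12 | 5-hydroxy-5-[(1S,2R,5R)-2-ethenyl-5-hydroxy-2-methyl-5-(propan-2-yl)cyclopentyl]pent-1-en-3-one (C5 epimers) | C=CC(=O)CC(O)[C@H]1[C@](O)(C(C)C)CC[C@]1(C)C=C | intermediate
13 | (3R,3aS,8aR)-3,4-dihydroxy-8a-methyl-3-(propan-2-yl)-2,3,3a,4,5,8a-hexahydroazulen-6(1H)-one (C4 epimers) | OC1CC(=O)C=C[C@@]2(C)CC[C@@](O)(C(C)C)[C@H]12 | intermediate
14 | (3R,3aS,6S,8aR)-6,8a-dimethyl-3-(propan-2-yl)-1,2,3,3a,4,5,6,8a-octahydroazulene-3,4,6-triol (C4 epimers) | OC1C[C@](C)(O)C=C[C@@]2(C)CC[C@@](O)(C(C)C)[C@H]12 | intermediate
15 | (3R,3aR,6S,8aR)-3,6-dihydroxy-6,8a-dimethyl-3-(propan-2-yl)-2,3,3a,5,6,8a-hexahydroazulen-4(1H)-one | O=C1C[C@](C)(O)C=C[C@@]2(C)CC[C@@](O)(C(C)C)[C@H]12 | intermediate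
16 | (3R,3aS,4S,6S,8aR)-6,8a-dimethyl-3-(propan-2-yl)-1,2,3,3a,4,5,6,8a-octahydroazulene-3,4,6-triol | O[C@H]1C[C@](C)(O)C=C[C@@]2(C)CC[C@@](O)(C(C)C)[C@H]12 | intermediate
17 | (3R,3aS,4S,6S,8aR)-3,6-dihydroxy-6,8a-dimethyl-3-(propan-2-yl)-1,2,3,3a,4,5,6,8a-octahydroazulen-4-yl 1H-imidazole-1-carboxylate | O=C(O[C@H]1C[C@](C)(O)C=C[C@@]2(C)CC[C@@](O)(C(C)C)[C@H]12)n1ccnc1 | intermediate
18 | (3R,3aS,4S,6S,8aR)-6-hydroxy-6,8a-dimethyl-3-(propan-2-yl)-1,2,3,3a,4,5,6,8a-octahydroazulene-3,4-diyl carbonate (cyclic; 1,3-dioxan-2-one through C3, C3a, C4) | O=C1O[C@H]2C[C@](C)(O)C=C[C@@]3(C)CC[C@@](O1)(C(C)C)[C@H]23 | intermediate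
19 | 4-bromo-2-methoxyphenol | COc1cc(Br)ccc1O | starting material
20 | (4-bromo-2-methoxyphenoxy)(tert-butyl)dimethylsilane | COc1cc(Br)ccc1O[Si](C)(C)C(C)(C)C | intermediate
21 | {4-[(tert-butyldimethylsilyl)oxy]-3-methoxyphenyl}lithium | COc1cc([Li])ccc1O[Si](C)(C)C(C)(C)C | intermediate
22 | (3R,3aS,4S,6S,8aR)-3,6-dihydroxy-6,8a-dimethyl-3-(propan-2-yl)-1,2,3,3a,4,5,6,8a-octahydroazulen-4-yl 4-[(tert-butyldimethylsilyl)oxy]-3-methoxybenzoate | COc1cc(C(=O)O[C@H]2C[C@](C)(O)C=C[C@@]3(C)CC[C@@](O)(C(C)C)[C@H]23)ccc1O[Si](C)(C)C(C)(C)C | intermediate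
23 | (3R,3aS,4S,6S,8aR)-3,6-dihydroxy-6,8a-dimethyl-3-(propan-2-yl)-1,2,3,3a,4,5,6,8a-octahydroazulen-4-yl 4-hydroxy-3-methoxybenzoate | COc1cc(C(=O)O[C@H]2C[C@](C)(O)C=C[C@@]3(C)CC[C@@](O)(C(C)C)[C@H]23)ccc1O | target

**Step count and risks**

Total steps: 14. Longest linear sequence: 13 (steps 1–12 and 14).

The three steps most likely to fail:

Step 4 (aldol-lactonization). Carbon–carbon bond formation between the neopentyl-type ammonium enolate and the hindered isopropyl ketone may be too slow, and facial control by the catalyst relative to the quaternary centre may be poor. The fallback sets out from keto acid 7. The acid would be converted into S-phenyl (3S)-3-ethenyl-3,7-dimethyl-6-oxooctanethioate F1 (PhSH, EDC, DMAP). The thioester α-position, the most acidic C–H in the molecule, would be enolized under soft conditions (MgBr2·OEt2, i-Pr2NEt, CH2Cl2). The metal thioester enolate should add to the ketone and the aldolate expel thiophenolate to close the β-lactone (thioester aldol-lactonization), which rejoins the route at 8. The lactone face would then be under substrate control, and the isomer cis to the methyl group would be separated by chromatography.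

Step 8 (ring-closing metathesis). Initiation and cyclization may be slow because one alkene sits on a quaternary carbon and the other is an electron-poor vinyl ketone, so oligomerization or catalyst decomposition could compete. The fallback sets out from 12. Luche reduction (NaBH4, CeCl3, MeOH) would give 1-[(1S,2R,5R)-2-ethenyl-5-hydroxy-2-methyl-5-(propan-2-yl)cyclopentyl]pent-4-ene-1,3-diol F2, whose allylic alcohol is a better metathesis partner. Ring closure (Grubbs II, CH2Cl2, 40 °C) would give (3R,3aS,8aR)-8a-methyl-3-(propan-2-yl)-1,2,3,3a,4,5,6,8a-octahydroazulene-3,4,6-triol F3. MnO2 should then oxidize only the allylic C6 hydroxyl, which comes back to the route at 13.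

Step 14 (carbonate opening). Closure of the strained cyclic carbonate in step 12 or its regioselective opening may fail, leaving the acyl group on the tertiary oxygen or allowing a second aryllithium addition to the ester. The fallback sets out from triol 16. The imidazole-1-carboxylate 17 would be prepared with CDI at 23 °C and isolated. The aryl Grignard reagent {4-[(tert-butyldimethylsilyl)oxy]-3-methoxyphenyl}magnesium bromide F4 (from 20, Mg, LiCl, THF; 3.5 equiv, two being consumed by the hydroxyls) would displace imidazole at the carbamate carbonyl at 0 °C. This is acyl substitution of an alkyl imidazole-1-carboxylate by a Grignard reagent, and it forms the same aryl–carbonyl bond without the temporary ring. It comes back to the route at silyl ether 22, which TBAF/AcOH converts into 23.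

**Further compounds**

F1 | step 4 | S-phenyl (3S)-3-ethenyl-3,7-dimethyl-6-oxooctanethioate | O=C(C[C@@](C)(C=C)CCC(=O)C(C)C)Sc1ccccc1
F2 | step 8 | 1-[(1S,2R,5R)-2-ethenyl-5-hydroxy-2-methyl-5-(propan-2-yl)cyclopentyl]pent-4-ene-1,3-diol (C1, C3 epimers) | C=CC(O)CC(O)[C@H]1[C@](O)(C(C)C)CC[C@]1(C)C=C
F3 | step 8 | (3R,3aS,8aR)-8a-methyl-3-(propan-2-yl)-1,2,3,3a,4,5,6,8a-octahydroazulene-3,4,6-triol (C4, C6 epimers) | OC1CC(O)C=C[C@@]2(C)CC[C@@](O)(C(C)C)[C@H]12
F4 | step 14 | {4-[(tert-butyldimethylsilyl)oxy]-3-methoxyphenyl}magnesium bromide | COc1cc([Mg]Br)ccc1O[Si](C)(C)C(C)(C)C
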